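Cyclohexene numbering used below: C1 = CH bearing the aryl group, C2=C3 = ring alkene (C3 bears CH3), C4 and C5 = CH2, C6 = quaternary carbon (CH3, styryl).
Retrosynthetic cuts, in order: the styryl C=C (olefination), then a helper formyl group is placed on C2, then C2=C3 and C5–C6 are cut together.
Enabling feature: the arc C5–C4–C3(–CH3) is the skeleton of methyl vinyl ketone, electrophilic at both ends. C6 and C2 lie 1,3 across benzylic C1, so they are the two alpha carbons of a 3-arylglutaraldehyde.
That dialdehyde is used as a chiral 2-ethoxy-3,4-dihydro-2H-pyran (temporary ring). In it only C6 is nucleophilic (enol ether), and C2 stays masked until the ring is unravelled.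
Forward order: coumarin aldehyde, (E)-2-methylenal, dihydropyran ring, [3+3] annulation with methyl vinyl ketone (closes the cyclohexene), second coumarin joined by phosphonate olefination, decarbonylation of the helper.
Stereochemistry: C1 comes from a catalytic asymmetric hetero-Diels–Alder reaction, C6 from addition anti to the aryl group on the temporary ring, and the (E)-alkene from the Horner–Wadsworth–Emmons reaction.

Key step: step 4

Assumption: the (1R,2S)-aminoindanol-derived chromium catalyst is taken to give the (4R) centre of 6. If the sense of induction is the opposite, the mirror-image ligand is used.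

Step 1
Reactants: 1 7-hydroxy-2-oxo-2H-chromene-8-carbaldehyde
Product: 2 7-methoxy-2-oxo-2H-chromene-8-carbaldehyde
Conditions: MeI, K2CO3, DMF, rt
Reagents that add atoms: methyl iodide, CI
Why: Williamson O-methylation of the only acidic OH, under a carbonate base that leaves the lactone and the non-enolisable aldehyde untouched.

Step 2
Reactants: 2 7-methoxy-2-oxo-2H-chromene-8-carbaldehyde; 3 2-(triphenyl-λ5-phosphanylidene)propanal
Product: 4 (E)-3-(7-methoxy-2-oxo-2H-chromen-8-yl)-2-methylprop-2-enal
Conditions: toluene, 100 °C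
Reagents that add atoms: none
Why: Wittig olefination with a stabilised, alpha-branched ylide should give the (E)-enal, and the hindered product enal should not react a second time.

Step 3
Reactants: 4 (E)-3-(7-methoxy-2-oxo-2H-chromen-8-yl)-2-methylprop-2-enal; 5 ethyl vinyl ether
Product: 6 8-[(2R,4R)-2-ethoxy-5-methyl-3,4-dihydro-2H-pyran-4-yl]-7-methoxy-2H-chromen-2-one (ethoxy cis to aryl)
Conditions: CrCl(L) (5 mol %; H2L = (1R,2S)-1-{[3-(1-adamantyl)-2-hydroxy-5-methylbenzylidene]amino}indan-2-ol), 4 Å MS, neat 5, rt
Reagents that add atoms: none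
Why: Catalytic asymmetric inverse-electron-demand hetero-Diels–Alder reaction of an enal (1-oxadiene) with a vinyl ether, in which the chiral trivalent chromium Lewis acid binds the formyl oxygen and shields one face, so the catalyst sets the benzylic centre (future C1) and endo approach places ethoxy cis to aryl.

Step 4
Reactants: 6 8-[(2R,4R)-2-ethoxy-5-methyl-3,4-dihydro-2H-pyran-4-yl]-7-methoxy-2H-chromen-2-one; 7 methyl vinyl ketone
Product: 10 (1S,2S)-2-(7-methoxy-2-oxo-2H-chromen-8-yl)-1,4-dimethylcyclohex-3-ene-1,3-dicarbaldehyde, via pyranopyran bis-acetal 8 (not isolated), via keto dialdehyde 9 (not isolated)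
Conditions: (a) 7 (excess), Yb(fod)3 (10 mol %; fod = 6,6,7,7,8,8,8-heptafluoro-2,2-dimethyloctane-3,5-dionate), BHT, neat, 60 °C, then excess 7 removed in vacuo; (b) AcOH–H2O–THF, 40 °C; (c) piperidine added, 70 °C
Reagents that add atoms: none
Why: Stage (a): the oxophilic trivalent ytterbium chelate activates 7 as a 1-oxadiene, whose CH2 terminus bonds to the nucleophilic, methyl-bearing enol ether carbon of 6 while its oxygen closes on the O-bearing carbon, a concerted suprafacial [4+2] closure (inverse-electron-demand hetero-Diels–Alder reaction) of a second temporary dihydropyran that makes the C5–C6 bond and the quaternary centre. Stages (b) and (c): aqueous acetic acid unravels bis-acetal 8 to keto dialdehyde 9, whose unhindered formyl group gives the piperidine enamine, and this attacks the methyl ketone in a 6-(enolexo)-exo-trig aldol closure of the carbocycle, loss of water leaving the C2=C3 double bond. The closest known reaction types are the lanthanide-catalysed cycloaddition of vinyl ketones to cyclic enol ethers and the piperidinium acetate cyclisation of 7-oxoalkanals to 2-methylcyclohex-1-ene-1-carbaldehydes. The only new stereocentre, C6, is controlled by the temporary ring: allylic 1,2-strain against the ring methyl group holds the aryl group pseudoaxial and the cis ethoxy group lies on the same face, so 7 should add to the opposite face, which after unravelling places the formyl group on C6 (the later styryl group) cis to the aryl group on C1. The step needs C6 to react with the CH2 end of 7 before C2 becomes nucleophilic, which is secured because C2 is an inert CH2 next to an acetal until stage (b) and excess 7 is stripped off before that. It also needs the enamine mode of aldolisation, which is secured because the formyl group on C6 has no alpha hydrogen and could only close a four-membered ring with C2, and because aldehyde enamines form faster than ketone enamines.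

Step 5
Reactants: 2 7-methoxy-2-oxo-2H-chromene-8-carbaldehyde
Product: 11 8-(hydroxymethyl)-7-methoxy-2H-chromen-2-one
Conditions: NaBH4, MeOH–CH2Cl2, 0 °C
Reagents that add atoms: none
Why: Chemoselective borohydride reduction, since the aromatic aldehyde is reduced much faster than the conjugated lactone.

Step 6
Reactants: 11 8-(hydroxymethyl)-7-methoxy-2H-chromen-2-one
Product: 12 8-(bromomethyl)-7-methoxy-2H-chromen-2-one
Conditions: PBr3, CH2Cl2, 0 °C
Reagents that add atoms: phosphorus tribromide, BrP(Br)Br
Why: Standard conversion of a benzylic alcohol into the bromide through its phosphite ester and bromide displacement.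

Step 7
Reactants: 12 8-(bromomethyl)-7-methoxy-2H-chromen-2-one
Product: 13 diethyl [(7-methoxy-2-oxo-2H-chromen-8-yl)methyl]phosphonate
Conditions: P(OEt)3, neat, 130 °C
Reagents that add atoms: triethyl phosphite, CCOP(OCC)OCC
Why: Michaelis–Arbuzov reaction of a reactive benzylic bromide.

Step 8
Reactants: 10 (1S,2S)-2-(7-methoxy-2-oxo-2H-chromen-8-yl)-1,4-dimethylcyclohex-3-ene-1,3-dicarbaldehyde; 13 diethyl [(7-methoxy-2-oxo-2H-chromen-8-yl)methyl]phosphonate
Product: 14 (5R,6R)-6-(7-methoxy-2-oxo-2H-chromen-8-yl)-5-[(E)-2-(7-methoxy-2-oxo-2H-chromen-8-yl)ethenyl]-2,5-dimethylcyclohex-1-ene-1-carbaldehyde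
Conditions: 13, NaN(SiMe3)2 (1.0 equiv), THF, −78 °C; then 10, −78 to 0 °C
Reagents that add atoms: none
Why: Horner–Wadsworth–Emmons olefination with a benzylic phosphonate is (E)-selective, and the anion should take the saturated formyl group because the other is a conjugated, tetrasubstituted enal flanked on both sides (beta-cyclocitral-like) and so is deactivated electronically and sterically.

Step 9
Reactants: 14 (5R,6R)-6-(7-methoxy-2-oxo-2H-chromen-8-yl)-5-[(E)-2-(7-methoxy-2-oxo-2H-chromen-8-yl)ethenyl]-2,5-dimethylcyclohex-1-ene-1-carbaldehyde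
Product: 15 8-[(1R,6R)-6-[(E)-2-(7-methoxy-2-oxo-2H-chromen-8-yl)ethenyl]-3,6-dimethylcyclohex-2-en-1-yl]-7-methoxy-2H-chromen-2-one
Conditions: RhCl(PPh3)3 (1.1 equiv), toluene, 110 °C
Reagents that add atoms: none
Why: Tsuji–Wilkinson decarbonylation (formyl C–H oxidative addition to monovalent rhodium, CO extrusion, reductive elimination) replaces the helper formyl group on C2 by hydrogen, keeps the double bond in place and touches no stereocentre.

Compound list
1 | 7-hydroxy-2-oxo-2H-chromene-8-carbaldehyde | O=Cc1c(O)ccc2ccc(=O)oc12 | starting material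
2 | 7-methoxy-2-oxo-2H-chromene-8-carbaldehyde | O=Cc1c(OC)ccc2ccc(=O)oc12 | intermediate
3 | 2-(triphenyl-λ5-phosphanylidene)propanal | CC(C=O)=P(c1ccccc1)(c1ccccc1)c1ccccc1 | starting material
4 | (E)-3-(7-methoxy-2-oxo-2H-chromen-8-yl)-2-methylprop-2-enal | O=C/C(C)=C/c1c(OC)ccc2ccc(=O)oc12 | intermediate
5 | ethyl vinyl ether | C=COCC | starting material
6 | 8-[(2R,4R)-2-ethoxy-5-methyl-3,4-dihydro-2H-pyran-4-yl]-7-methoxy-2H-chromen-2-one | CCO[C@H]1C[C@@H](c2c(OC)ccc3ccc(=O)oc23)C(C)=CO1 | intermediate
7 | methyl vinyl ketone (but-3-en-2-one) | CC(=O)C=C | starting material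
8 | 8-[(2R,4S,4aS,8aR)-2-ethoxy-4a,7-dimethyl-3,4,4a,5-tetrahydro-2H,8aH-pyrano[2,3-b]pyran-4-yl]-7-methoxy-2H-chromen-2-one (cis-fused) | CCO[C@H]1C[C@@H](c3c(OC)ccc4ccc(=O)oc34)[C@]2(C)CC=C(C)O[C@@H]2O1 | intermediate
9 | (2S,3S)-3-(7-methoxy-2-oxo-2H-chromen-8-yl)-2-methyl-2-(3-oxobutyl)pentanedial | O=C[C@@](C)(CCC(C)=O)[C@H](c1c(OC)ccc2ccc(=O)oc12)CC=O | intermediate
10 | (1S,2S)-2-(7-methoxy-2-oxo-2H-chromen-8-yl)-1,4-dimethylcyclohex-3-ene-1,3-dicarbaldehyde | O=C[C@@]1(C)CCC(C)=C(C=O)[C@H]1c1c(OC)ccc2ccc(=O)oc12 | intermediate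
11 | 8-(hydroxymethyl)-7-methoxy-2H-chromen-2-one | OCc1c(OC)ccc2ccc(=O)oc12 | intermediate
12 | 8-(bromomethyl)-7-methoxy-2H-chromen-2-one | BrCc1c(OC)ccc2ccc(=O)oc12 | intermediate
13 | diethyl [(7-methoxy-2-oxo-2H-chromen-8-yl)methyl]phosphonate | CCOP(=O)(Cc1c(OC)ccc2ccc(=O)oc12)OCC | intermediate
14 | (5R,6R)-6-(7-methoxy-2-oxo-2H-chromen-8-yl)-5-[(E)-2-(7-methoxy-2-oxo-2H-chromen-8-yl)ethenyl]-2,5-dimethylcyclohex-1-ene-1-carbaldehyde | COc1ccc2ccc(=O)oc2c1/C=C/[C@@]1(C)CCC(C)=C(C=O)[C@H]1c1c(OC)ccc2ccc(=O)oc12 | intermediate
15 | 8-[(1R,6R)-6-[(E)-2-(7-methoxy-2-oxo-2H-chromen-8-yl)ethenyl]-3,6-dimethylcyclohex-2-en-1-yl]-7-methoxy-2H-chromen-2-one | COc1ccc2ccc(=O)oc2c1/C=C/[C@@]1(C)CCC(C)=C[C@H]1c1c(OC)ccc2ccc(=O)oc12 | target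

Total step count: 9. Longest linear sequence: 6 (steps 1, 2, 3, 4, 8, 9).

Steps most likely to fail

Step 4. Cycloaddition at a trisubstituted enol ether carbon next to a bulky benzylic centre may be slower than oligomerisation of 7. In stage (c) the ketone-side aldol modes may also compete. The fallback sets out from 6 and comes back at 10, and it replaces the polar cycloaddition by a radical conjugate addition. Bromoetherification of the enol ether of 6 with N-bromosuccinimide in ethanol gives the tertiary bromo bis-acetal F1. Its tertiary radical, generated with (Me3Si)3SiH and AIBN in benzene at 80 °C in the presence of excess 7, should add to 7 (Giese reaction) anti to the aryl group and give the keto bis-acetal F2. Treating F2 with aqueous acetic acid and then piperidine unravels and cyclises it through 9 to 10.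

Step 9. Insertion of rhodium into the doubly flanked formyl C–H bond may be slow. At the temperature then needed, double-bond migration or cycloreversion of the vinylcyclohexene could set in on the fully assembled molecule. The fallback sets out from 10 and comes back at 15, and it removes the helper before the second coumarin is attached. The saturated formyl group of 10 is masked selectively with 1,2-bis(trimethylsilyloxy)ethane and catalytic Me3SiOSO2CF3 at −78 °C, where conjugated hindered enals acetalise much more slowly, to give the dioxolane enal F3. This small, robust compound tolerates forcing decarbonylation with RhCl(PPh3)3 in benzonitrile at 150 °C and gives the dioxolane alkene F4. Aqueous acid then frees the monoaldehyde F5, and its only formyl group is olefinated with the anion of 13 to give 15.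

Step 8. Discrimination between the two formyl groups may be poor, and a di-ortho-substituted benzylic anion may add only slowly to a neopentyl aldehyde. Gamma-deprotonation of the enal could then consume the anion. The fallback sets out from 10 and comes back at 14. It builds the alkene with a small ylide and attaches the arene by palladium catalysis. One equivalent of Ph3P=CH2 at −78 °C converts the saturated formyl group into the vinyl enal F6. Umbelliferone is iodinated with I2 and KI in aqueous ammonia to 8-iodo-7-hydroxycoumarin F7, which is methylated with MeI and K2CO3 to 8-iodo-7-methoxycoumarin F8. A Heck reaction of F6 and F8 (Pd(OAc)2, P(o-tolyl)3, K2CO3, DMF, 90 °C) should give the (E)-styryl compound 14, because the quaternary allylic carbon offers no competing beta-hydride path.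

Further compounds
F1 | step 4 | 8-[(4S,6R)-3-bromo-2,6-diethoxy-3-methyloxan-4-yl]-7-methoxy-2H-chromen-2-one (mixture at C2 and C3 of the oxane) | CCO[C@H]1C[C@@H](c2c(OC)ccc3ccc(=O)oc23)C(C)(Br)C(OCC)O1
F2 | step 4 | 8-[(3S,4S,6R)-2,6-diethoxy-3-methyl-3-(3-oxobutyl)oxan-4-yl]-7-methoxy-2H-chromen-2-one (mixture at C2 of the oxane) | CCO[C@H]1C[C@@H](c2c(OC)ccc3ccc(=O)oc23)[C@](C)(CCC(C)=O)C(OCC)O1
F3 | step 9 | (5S,6S)-5-(1,3-dioxolan-2-yl)-6-(7-methoxy-2-oxo-2H-chromen-8-yl)-2,5-dimethylcyclohex-1-ene-1-carbaldehyde | O1CCOC1[C@@]2(C)CCC(C)=C(C=O)[C@H]2c1c(OC)ccc2ccc(=O)oc12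
F4 | step 9 | 8-[(1S,6S)-6-(1,3-dioxolan-2-yl)-3,6-dimethylcyclohex-2-en-1-yl]-7-methoxy-2H-chromen-2-one | O1CCOC1[C@@]2(C)CCC(C)=C[C@H]2c1c(OC)ccc2ccc(=O)oc12
F5 | step 9 | (1S,2S)-2-(7-methoxy-2-oxo-2H-chromen-8-yl)-1,4-dimethylcyclohex-3-ene-1-carbaldehyde | O=C[C@@]1(C)CCC(C)=C[C@H]1c1c(OC)ccc2ccc(=O)oc12
F6 | step 8 | (5R,6R)-5-ethenyl-6-(7-methoxy-2-oxo-2H-chromen-8-yl)-2,5-dimethylcyclohex-1-ene-1-carbaldehyde | C=C[C@@]1(C)CCC(C)=C(C=O)[C@H]1c1c(OC)ccc2ccc(=O)oc12
F7 | step 8 | 7-hydroxy-8-iodo-2H-chromen-2-one | Oc1ccc2ccc(=O)oc2c1I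
F8 | step 8 | 8-iodo-7-methoxy-2H-chromen-2-one | COc1ccc2ccc(=O)oc2c1I
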